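The readings come from a simulation with constants of no real substance, and the scatter is random.

Count what is left, not what is made.

- blue: solid substrate 10 mM; gas 5.5 mM (held); the very flask that is asked about, followed so far
- flask: solid substrate 10 mM; gas 5.5 mM (held); time 15 h

- blue (time / h: target / %, solid product / %): 0.250: 0, 0.3; 0.833: 2.5, 0; 1.33: 5.5, 0.6; 2.00: 9.4, 0.2; 3.00: 15.4, 0

(each reading ± 0.5 percentage points)

1. the target and solid product together standing at 15 h, as a percentage of the solid substrate charged
2. concentration of dissolved substrate in solution at 15 h, in percent of saturation

- target is meant together with its solid product
- solid, in amounts per volume of the solution: solid substrate, solid product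
- at the start none of the gas is in solution
- at the start none of the solid substrate is in solution
- dissolved substrate means what is dissolved; the solid is not counted in it

Take the blue run from 0.833 h to 3.00 h: the target climbs at 0.595 mM h⁻¹, a zero-order stretch. At 0.833 h the fraction left is 97.5% of the charge. Divide that amount by the slope and add the hour, and you have the run-out time, the hour at which this line reaches the whole charge: 17.2 h. On this line, what is left at any earlier hour is the slope times the time still to run. Assume the line holds, and at 15 h this flask has 13.2% left and 86.8% made, give or take 4.6 percentage points from the scatter of the two readings. The blue run reads no dissolved substrate, so I name no percent of saturation.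

The forecast stands at 85% and 90% of saturation: “The solution should therefore be near saturation”. The flask gives 82.4% and 5.29% of saturation.

    solid product ⇌ target, rate k1*(cs1 - [target]) while solid is left; crystals form when [target] > cs1 (solubility = 3.20 mM, k = 4.30 h⁻¹)
    gas ⇌ partner, rate k2*(csat - [partner]) (kL = 0.880 h⁻¹)
    solid substrate ⇌ dissolved substrate, rate k3*(cs3 - [dissolved substrate]) while solid is left; crystals form when [dissolved substrate] > cs3 (solubility = 1.90 mM, k = 0.310 h⁻¹)
    partner → decomposed reagent (k = 0.200 h⁻¹)
    dissolved substrate + partner → target (k = 1400 M⁻¹ h⁻¹)

In this flask at 15 h, dissolved substrate lasts 0.180 h against partner at 3.96 mM, while the solid refills the solution on a time of 3.23 h, longer. Dissolving is the rate-limiting step of this flask, and at 6.35 h the making of dissolved substrate over its using up, each step taken net, stands at 1.00, a quasi-steady state. This flask has 17.6% left at 15 h, 4.5 points above my figure and inside the margin. For the neighbour flask read at 4.0 h, the run-out time gives 78.6% left, and that flask has 79% still there.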